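There are 6 questions here, a leader and its share in each of 3 flasks, and since the flasks have the same charge and differ in the time of reading, they are one question put at 3 times.

    G + Q → G.Q (k1 = 0.48 M⁻¹ h⁻¹)
    J → Q (k2 = 0.38 h⁻¹)
    L ⇌ G.Q, rate k3*(cs3 - [G.Q]) while solid is left; crystals form when [G.Q] > cs3 (cs3 = 0.053 M, k3 = 13 h⁻¹)
    J + G.Q ⇌ J.G.Q, settled at all times (K4 = 7.1 M⁻¹)

the same everywhere: J 0.087 M; G 0.261 M
- dusk: time 80 min
- autumn: time 160 min
- spring: time 320 min

* which of these there is most of at the end, counted by the J in it, dusk (G.Q / Q / J)
* which of these there is most of at the end, counted by the J in it, autumn (G.Q / Q / J)
* which of these there is most of at the end, counted by the J in it, spring (G.Q / Q / J)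
* amount of the one of these that there is most of at the end, in percent of the J charged, dusk
* amount of the one of these that there is most of at the end, in percent of the J charged, autumn
* amount of the one of these that there is most of at the end, in percent of the J charged, spring

- in percentages every species weighs as the J in it: one J.G.Q counts as two
- for G.Q the L and J.G.Q are counted in
- as a solid, counted per litre of solution: L
- in an amount of G.Q, one J.G.Q counts as one G.Q
- run time (dusk): 80 min

*What does J do on its own?* It goes to Q by a first-order step with a half-life of 110 min. Take the case of Q with no drain: what leaves J arrives in Q, the two fractions of the charge are mirror images, and they meet at half of the charge at that half-life, which is the zero of my scale.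

*But Q is drained. How hard?* G takes Q, and with G held at its charge this is a pseudo-first-order drain whose half-life of 5.5 h is longer than that of J, so the drain ratio ρ, the drain constant over the supply constant, is 0.330, with zero as the symmetric case.

*Where does that move the meeting?* The textbook solution for two first-order steps in a row, with the fraction in J set equal to the fraction in Q, gives the logarithm of 2 minus ρ, divided by 1 minus ρ and by 0.38 h⁻¹, which is 121 min. This crossing time, the moment when the fraction still J equals the fraction standing as Q, lies later than the half-life and is what I carry: before it J stands above Q, after it Q stands above J.

*So what do you commit to?* At dusk, 80 min comes before the crossing, so J leads with 60.3%; 160 min and 320 min come after it, so Q leads with 52.7% in autumn and 56.8% in spring.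

*And G.Q, which might overtake or crystallise?* In spring my remainder for G.Q is 30.0%, less than Q and less than the 60.9% of the charge that the solubility allows. The weak spot is J.G.Q, for which the constant of step 4 times J at the start of dusk comes to 0.62, and I leave it out of the reckoning.

The forecast names J at dusk with 59% (56% to 62%), Q in autumn with 52% (48% to 55%), and Q in spring with 57% (53% to 61%), on the ground that “J leads at 80 min and Q leads from 160 min onward”; its dusk figure is lower than mine, and so is its autumn figure.

The simulation gives J at 59.5% at dusk, Q at 52.2% in autumn and Q at 56.8% in spring.

The leader changes between 80 min and 160 min, where my reckoned crossing time of 121 min lies, and the time of reading is what moves J: spring holds 12.7% of J, against 59.5% with the difference in time taken away. The spring flask also holds 4.14% as J.G.Q, which my reckoning does not have, and that is less than the gap between Q at 56.8% and G.Q at 28.4%.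

The neighbouring flask is the autumn flask stopped at 60.0 min, earlier than the crossing time, so J should lead there; it does, with 67.9% against 29.5% of Q.

The constants used here were chosen freely; no experiment stands behind them.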